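(The data were computed for substances that don't exist, noise included.)

Friday's run is this very flask followed up to 40.0 min, so I began from its readings.

| flask | solid substrate | remark | time |
|---|---|---|---|
| Friday's | 0.050 M | the very flask that is asked about, followed so far |  |
| flask | 0.050 M |  | 5.0 h |

Friday's run (percent of the solid substrate charged)

| time / min | solid substrate / % | target / % |
|---|---|---|
| 5.00 | 87.8 | 2.7 |
| 10.0 | 76.2 | 2.7 |
| 15.0 | 65.8 | 2.7 |
| 20.0 | 54.6 | 4.2 |
| 25.0 | 42.3 | 4.5 |
| 30.0 | 31.2 | 4.9 |
| 40.0 | 10.1 | 6.4 |

(scatter of a reading: 0.5 percentage points)

- percentages count the solid substrate that a species holds: one homo dimer counts as two
- solid, in amounts per volume of the solution: solid substrate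
- the earlier runs were read with a standard deviation of 0.5 percentage points
- steps that have been proposed: 2 starting material -> homo dimer; solid substrate <-> starting material; starting material <-> target; starting material <-> isomer of the product A; target <-> isomer of the product B
- at the start none of the solid substrate is in solution
- what has only dissolved of solid substrate counts as not reacted

- part of the solid substrate that has turned into other species by 5.0 h (what has only dissolved does not count)
- how much target there is at 5.0 h, in percent of the solid substrate charged
- how much isomer of the product B there is at 5.0 h, in percent of the solid substrate charged

By 40.0 min in Friday's run the solid substrate read 10.1%, so 89.9% of the charge had left it, but target read 6.4%. So I counted turnovers. The part of the charge that was neither solid substrate nor target came to 13.0 times the target present, and this turnover count, unread amount per amount of target, had also read 13.0 at 30.0 min. I took it as holding within the scatter. If it held until the whole charge had left the solid, target would be 7.14%. But the count does not divide the unread part among the other species, so I committed to target and nothing further.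

The forecast gave 96% conversion, 6% target, lower than mine, and 3% isomer of the product B, holding that “dimer, being irreversible, takes nearly everything”.

The flask gave 98.0% conversion, 5.88% target and 88.2% isomer of the product B.

    2 starting material → homo dimer (k = 0.00110 L mol⁻¹ min⁻¹)
    solid substrate ⇌ starting material, rate k2*(cs2 - [starting material]) while solid is left; crystals form when [starting material] > cs2 (solubility = 21.0 mM, k = 0.0650 min⁻¹)
    starting material ⇌ target (K = 3.00, k = 0.270 min⁻¹)
    starting material ⇌ isomer of the product A (K = 2.00, k = 0.100 min⁻¹)
    target ⇌ isomer of the product B (K = 15.0, k = 0.740 min⁻¹)

At 5.00 h the turnover count read 16.0 in this flask and 16.0 in the flask charged with 0.085 M of solid substrate. In this flask, of the turnover up to 5.00 h, half of the step from target to isomer of the product B was done by 0.512 h, later than the 0.361 h for the going into solution of solid substrate, and at 5.00 h isomer of the product B stood at 15.0 times the target.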